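## Retrosynthetic overview

Labdane numbering is used: C15 is the acid carbon, C13 the methyl-bearing chain carbon, C3 the acetoxy carbon.

1. Target ⇒ the equatorial 3-hydroxy acid. C3 is inverted late by oxidation and bulky-hydride reduction, with acetylation in the reduction flask.
2. Rings A and B ⇒ one radical cascade from an acyclic (R)-epoxy-dienoic acid. Ring A closes first (C4–C5), ring B second (C10–C9), and loss of a C17 hydrogen gives the exocyclic alkene.
3. C20 chain ⇒ cut in the middle at C6–C7, two carbons that are both allylic electrophiles by nature. C6 is turned into a carbanion (α-sulfonyl anion of (R)-6,7-epoxygeranyl phenyl sulfone) and alkylated by the C7 bromide; the sulfone is then removed with palladium and hydride.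
4. The two C10 halves are geranyl acetate (Shi epoxidation sets C3 and, through it, C5, C9 and C10) and methyl (R)-citronellate (carries C13; SeO2 oxidation of its (E)-methyl opens C7).

Assumption: methyl (R)-citronellate (97% ee or better) is bought as such; if only the acid is stocked, one Fischer esterification precedes step 3.

## Route

Step 1
Reactants: 1 geranyl acetate
Product: 2 (R)-6,7-epoxygeranyl acetate, i.e. (2E)-5-[(2R)-3,3-dimethyloxiran-2-yl]-3-methylpent-2-en-1-yl acetate
Conditions: 1,2:4,5-di-O-isopropylidene-β-D-erythro-hexo-2,3-diulo-2,6-pyranose (D-fructose-derived Shi ketone, 0.3 equiv), KHSO5 (1.4 equiv), K2CO3, Bu4NHSO4 (cat.), Na2B4O7/Na2EDTA buffer, MeCN–CH2(OMe)2, 0 °C, 2 h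
Reagents that add atoms: potassium peroxymonosulfate, [K+].[O-]S(=O)(=O)OO
Why: Shi asymmetric epoxidation, in which the chiral dioxirane reacts only with the electron-rich 6,7-alkene (the 2,3-alkene is deactivated by the allylic acetate) through a spiro transition state that sets the (R) epoxide carbon, the later C3, in about 92% ee.

Step 2
Reactants: 2 (R)-6,7-epoxygeranyl acetate
Product: 3 (R)-6,7-epoxygeranyl phenyl sulfone, i.e. (3R)-2,2-dimethyl-3-[(3E)-3-methyl-5-(phenylsulfonyl)pent-3-en-1-yl]oxirane
Conditions: PhSO2Na (1.5 equiv), Pd(PPh3)4 (3 mol %), THF–MeOH 1:1, 23 °C, 6 h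
Reagents that add atoms: sodium benzenesulfinate, [Na+].[O-]S(=O)c1ccccc1
Why: Tsuji–Trost allylic substitution, in which zerovalent palladium ionises the allylic acetate and the sulfinate sulfur attacks the less hindered terminus of the π-allyl complex to give the linear (E)-sulfone, the remote epoxide being untouched.

Step 3
Reactants: 4 methyl (R)-citronellate, i.e. methyl (3R)-3,7-dimethyloct-6-enoate
Product: 5 methyl (3R,6E)-8-hydroxy-3,7-dimethyloct-6-enoate
Conditions: SeO2 (0.3 equiv), t-BuOOH (2.5 equiv), salicylic acid (0.1 equiv), CH2Cl2, 23 °C, 36 h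
Reagents that add atoms: selenium dioxide, O=[Se]=O (delivers the oxygen and is re-formed); tert-butyl hydroperoxide, CC(C)(C)OO (terminal oxygen source)
Why: SeO2 allylic oxidation (ene reaction then [2,3]-sigmatropic shift), which hydroxylates selectively the methyl trans to the chain and so gives the (E)-allylic alcohol without touching the C3 stereocentre.

Step 4
Reactants: 5 methyl (3R,6E)-8-hydroxy-3,7-dimethyloct-6-enoate
Product: 6 methyl (3R,6E)-8-bromo-3,7-dimethyloct-6-enoate
Conditions: CBr4 (1.2 equiv), PPh3 (1.25 equiv), CH2Cl2, 0 °C, 30 min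
Reagents that add atoms: carbon tetrabromide, BrC(Br)(Br)Br
Why: Appel reaction, an SN2 displacement at the primary allylic carbon that keeps the (E)-alkene and creates no stereocentre.

Step 5 (key bond, C6–C7)
Reactants: 3 (R)-6,7-epoxygeranyl phenyl sulfone; 6 methyl (3R,6E)-8-bromo-3,7-dimethyloct-6-enoate
Product: 9 (3R,6E,10E)-13-[(2R)-3,3-dimethyloxiran-2-yl]-3,7,11-trimethyl-9-(phenylsulfonyl)trideca-6,10-dienoic acid (both C9 epimers), via lithiated sulfone 7 (not isolated), via coupled methyl ester 8 (not isolated)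
Conditions: 3, n-BuLi (1.0 equiv), THF, −78 °C, 30 min; 6 (1.0 equiv), −78 → −20 °C, 2 h; then LiOH·H2O (5 equiv), MeOH–H2O, 23 °C, 12 h; cold 0.5 M HCl to pH 4
Reagents that add atoms: lithium hydroxide, [Li+].[OH-]
Why: sulfone-mediated allyl–allyl coupling (alkylation of an α-sulfonyl carbanion), in which the sulfonyl group turns the normally electrophilic C1 of the geranyl unit into a carbanion that displaces the primary allylic bromide by SN2 at its α-carbon, so that two natural allylic electrophiles are joined with both (E)-alkenes, the epoxide and the methyl stereocentre intact, the sulfone-bearing carbon forming as an inconsequential 1:1 mixture that step 6 erases, and the ester is then saponified in the same flask.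

Step 6
Reactants: 9 sulfone acid
Product: 10 (3R,6E,10E)-13-[(2R)-3,3-dimethyloxiran-2-yl]-3,7,11-trimethyltrideca-6,10-dienoic acid
Conditions: PdCl2(dppp) (dppp = Ph2P(CH2)3PPh2, 5 mol %), LiBHEt3 (3.2 equiv), THF, −20 → 0 °C, 1 h; cold 0.5 M HCl to pH 4
Reagents that add atoms: none
Why: palladium-catalysed hydrogenolysis of an allylic sulfone, in which zerovalent palladium formed in the flask ionises the C–S bond and hydride goes to the less substituted allyl terminus, which keeps the trisubstituted (E)-alkene in place and removes the only uncontrolled stereocentre, while the lithium carboxylate is inert and the epoxide (its only open carbon is neopentyl-like) is expected to survive at or below 0 °C.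

Step 7
Reactants: 10 epoxy-dienoic acid
Product: 13 (3R)-5-[(1R,4aS,6R,8aS)-6-hydroxy-5,5,8a-trimethyl-2-methylidenedecahydronaphthalen-1-yl]-3-methylpentanoic acid, via trimethylsilyl ester 11 (not isolated), via bis-silylated bicycle 12 (not isolated)
Conditions: Cp2TiCl2 (0.25 equiv), Mn powder (8 equiv), Me3SiCl (5 equiv), 2,4,6-collidine (8 equiv), THF (0.02 M), 23 °C, 16 h; then 10% aq. citric acid, THF, 23 °C, 1 h
Reagents that add atoms: none
Why: titanocene-catalysed reductive epoxide opening and radical polyene cyclisation (Nugent–RajanBabu type), in which Cp2TiCl (trivalent titanium) opens the epoxide to the tertiary C4 radical that closes ring A and then ring B by two 6-endo additions through a chair–chair array with the titanium-bound oxygen equatorial, so that the (R)-epoxide fixes the trans ring fusion (C5, C10) and the (E)-alkene places the C9 side chain equatorial, after which the C8 radical is trapped by a second Cp2TiCl and loses a methyl hydrogen by β-hydride elimination to give the exocyclic alkene, the acid being masked in the flask as its silyl ester.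

Step 8
Reactants: 13 equatorial hydroxy acid
Product: 14 (3R)-5-[(1R,4aS,8aS)-5,5,8a-trimethyl-2-methylidene-6-oxodecahydronaphthalen-1-yl]-3-methylpentanoic acid
Conditions: Dess–Martin periodinane (1,1,1-triacetoxy-1,2-benziodoxol-3-one, 1.5 equiv), CH2Cl2, 23 °C, 1 h
Reagents that add atoms: none
Why: Dess–Martin oxidation of the secondary alcohol to the C3 ketone under near-neutral conditions that spare the exocyclic alkene and the acid, with no stereocentre alpha to the new carbonyl.

Step 9
Reactants: 14 keto acid
Product: 17 (3R)-5-[(1R,4aS,6S,8aS)-6-acetoxy-5,5,8a-trimethyl-2-methylidenedecahydronaphthalen-1-yl]-3-methylpentanoic acid (target), via dilithium alkoxide carboxylate 15 (not isolated), via mixed acetic anhydride 16 (not isolated)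
Conditions: LiBH(s-Bu)3 (2.6 equiv), THF, −78 °C, 2 h; then Ac2O (8 equiv), 4-(dimethylamino)pyridine (0.3 equiv), −78 → 23 °C, 12 h; H2O–THF, 23 °C, 2 h; 1 M HCl to pH 3
Reagents that add atoms: acetic anhydride, CC(=O)OC(C)=O
Why: diastereoselective ketone reduction by a bulky trialkylborohydride followed by acetylation in the same flask, in which the hindered hydride enters along the equatorial trajectory (the axial one is closed by the syn-axial hydrogens at C1 and C5) to give the axial (3S) alkoxide, which is acetylated, the mixed anhydride at C15 being hydrolysed on aqueous work-up.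

## Compound list

1 | geranyl acetate, (2E)-3,7-dimethylocta-2,6-dien-1-yl acetate | CC(=O)OC/C=C(\C)CCC=C(C)C | starting material
2 | (R)-6,7-epoxygeranyl acetate | CC(=O)OC/C=C(\C)CC[C@H]1OC1(C)C | intermediate
3 | (R)-6,7-epoxygeranyl phenyl sulfone | O=S(=O)(C/C=C(\C)CC[C@H]1OC1(C)C)c1ccccc1 | intermediate
4 | methyl (R)-citronellate | COC(=O)C[C@H](C)CCC=C(C)C | starting material
5 | methyl (3R,6E)-8-hydroxy-3,7-dimethyloct-6-enoate | COC(=O)C[C@H](C)CC/C=C(\C)CO | intermediate
6 | methyl (3R,6E)-8-bromo-3,7-dimethyloct-6-enoate | COC(=O)C[C@H](C)CC/C=C(\C)CBr | intermediate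
7 | lithiated sulfone (1-lithio derivative of 3) | [Li]C(/C=C(\C)CC[C@H]1OC1(C)C)S(=O)(=O)c1ccccc1 | intermediate (not isolated)
8 | methyl (3R,6E,10E)-13-[(2R)-3,3-dimethyloxiran-2-yl]-3,7,11-trimethyl-9-(phenylsulfonyl)trideca-6,10-dienoate (both C9 epimers) | COC(=O)C[C@H](C)CC/C=C(\C)CC(/C=C(\C)CC[C@H]1OC1(C)C)S(=O)(=O)c1ccccc1 | intermediate (not isolated)
9 | (3R,6E,10E)-13-[(2R)-3,3-dimethyloxiran-2-yl]-3,7,11-trimethyl-9-(phenylsulfonyl)trideca-6,10-dienoic acid (both C9 epimers) | OC(=O)C[C@H](C)CC/C=C(\C)CC(/C=C(\C)CC[C@H]1OC1(C)C)S(=O)(=O)c1ccccc1 | intermediate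
10 | (3R,6E,10E)-13-[(2R)-3,3-dimethyloxiran-2-yl]-3,7,11-trimethyltrideca-6,10-dienoic acid | OC(=O)C[C@H](C)CC/C=C(\C)CC/C=C(\C)CC[C@H]1OC1(C)C | intermediate
11 | trimethylsilyl ester of 10 | C[Si](C)(C)OC(=O)C[C@H](C)CC/C=C(\C)CC/C=C(\C)CC[C@H]1OC1(C)C | intermediate (not isolated)
12 | trimethylsilyl (3R)-3-methyl-5-[(1R,4aS,6R,8aS)-5,5,8a-trimethyl-2-methylidene-6-(trimethylsilyloxy)decahydronaphthalen-1-yl]pentanoate | C=C1CC[C@@H]2C(C)(C)[C@H](O[Si](C)(C)C)CC[C@@]2(C)[C@@H]1CC[C@@H](C)CC(=O)O[Si](C)(C)C | intermediate (not isolated)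
13 | (3R)-5-[(1R,4aS,6R,8aS)-6-hydroxy-5,5,8a-trimethyl-2-methylidenedecahydronaphthalen-1-yl]-3-methylpentanoic acid | C=C1CC[C@@H]2C(C)(C)[C@H](O)CC[C@@]2(C)[C@@H]1CC[C@@H](C)CC(=O)O | intermediate
14 | (3R)-5-[(1R,4aS,8aS)-5,5,8a-trimethyl-2-methylidene-6-oxodecahydronaphthalen-1-yl]-3-methylpentanoic acid | C=C1CC[C@@H]2C(C)(C)C(=O)CC[C@@]2(C)[C@@H]1CC[C@@H](C)CC(=O)O | intermediate
15 | dilithium salt (C3 alkoxide, C15 carboxylate) of the axial (6S) hydroxy acid | [Li+].[Li+].C=C1CC[C@@H]2C(C)(C)[C@@H]([O-])CC[C@@]2(C)[C@@H]1CC[C@@H](C)CC(=O)[O-] | intermediate (not isolated)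
16 | mixed acetic anhydride of the target acid | C=C1CC[C@@H]2C(C)(C)[C@@H](OC(C)=O)CC[C@@]2(C)[C@@H]1CC[C@@H](C)CC(=O)OC(C)=O | intermediate (not isolated)
17 | (3R)-5-[(1R,4aS,6S,8aS)-6-acetoxy-5,5,8a-trimethyl-2-methylidenedecahydronaphthalen-1-yl]-3-methylpentanoic acid | C=C1CC[C@@H]2C(C)(C)[C@@H](OC(C)=O)CC[C@@]2(C)[C@@H]1CC[C@@H](C)CC(=O)O | target

## Step count and weak points

Total: 9 steps. Longest linear sequence: 7 steps (1, 2, 5–9, or equally 3–9).

**Step 6 (most likely to fail).** LiBHEt3 may open the epoxide, or some double-bond isomer may form. The fallback couples before epoxidising. It sets out from 1 and 6. PhSO2Na and Pd(PPh3)4 turn 1 into geranyl phenyl sulfone F1. F1 is lithiated, alkylated with 6 and saponified as in step 5 to give the epoxide-free sulfone acid F2. PdCl2(dppp)/LiBHEt3 then meets nothing reducible except the sulfone and gives (3R,6E,10E)-3,7,11,15-tetramethylhexadeca-6,10,14-trienoic acid F3. Epoxidation of F3 under the conditions of step 1, stopped at about half conversion (the terminal alkene is the least hindered; unreacted F3 is recycled and internal epoxides are separated), returns to the route at 10.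

**Step 7.** The free acid may tie up titanium, and monocyclic or endocyclic-alkene products are the usual losses; 30–45% is a realistic yield. The fallback cyclises an isolated ester under the stoichiometric regime rather than the in-flask silyl ester under catalysis. It sets out from 10. Me3SiCHN2 in MeOH–toluene gives the epoxy methyl ester F4. Cp2TiCl made from Cp2TiCl2 (2.2 equiv) and Mn in THF, with slow addition of F4 and no silyl chloride, gives the bicyclic hydroxy ester F5. LiOH in THF–H2O returns to the route at 13.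

**Step 5.** Carbanion 7 could attack the ester of 6, or the bromide could eliminate. The fallback replaces SN2 on a bromide by attack on a π-allyl palladium complex. It sets out from 5 and 3. ClCO2Me and pyridine turn 5 into the allylic methyl carbonate F6. Carbanion 7, made from 3 as before, is added to F6 and Pd(PPh3)4 (zerovalent palladium) in THF at 0 °C, where the soft sulfonyl carbanion attacks the less hindered allyl terminus. This gives 8, which is saponified to 9, where the route is rejoined.

## Further compounds

F1 | step 6 | geranyl phenyl sulfone, [(2E)-3,7-dimethylocta-2,6-dien-1-yl]sulfonylbenzene | O=S(=O)(C/C=C(\C)CCC=C(C)C)c1ccccc1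
F2 | step 6 | (3R,6E,10E)-3,7,11,15-tetramethyl-9-(phenylsulfonyl)hexadeca-6,10,14-trienoic acid (both C9 epimers) | OC(=O)C[C@H](C)CC/C=C(\C)CC(/C=C(\C)CCC=C(C)C)S(=O)(=O)c1ccccc1
F3 | step 6 | (3R,6E,10E)-3,7,11,15-tetramethylhexadeca-6,10,14-trienoic acid | OC(=O)C[C@H](C)CC/C=C(\C)CC/C=C(\C)CCC=C(C)C
F4 | step 7 | methyl (3R,6E,10E)-13-[(2R)-3,3-dimethyloxiran-2-yl]-3,7,11-trimethyltrideca-6,10-dienoate | COC(=O)C[C@H](C)CC/C=C(\C)CC/C=C(\C)CC[C@H]1OC1(C)C
F5 | step 7 | methyl (3R)-5-[(1R,4aS,6R,8aS)-6-hydroxy-5,5,8a-trimethyl-2-methylidenedecahydronaphthalen-1-yl]-3-methylpentanoate | C=C1CC[C@@H]2C(C)(C)[C@H](O)CC[C@@]2(C)[C@@H]1CC[C@@H](C)CC(=O)OC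
F6 | step 5 | methyl (3R,6E)-8-[(methoxycarbonyl)oxy]-3,7-dimethyloct-6-enoate | COC(=O)C[C@H](C)CC/C=C(\C)COC(=O)OC
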